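**Retrosynthetic overview**
- Numbering used: O1, C2 (bears CH2OH), C3 (bears aryl), O4, C6 (enal), C8 (OMe). The pendant aryl ring has a free 4-OH para to C3 of the 2,3-dihydro-1,4-benzodioxine ring. The C3–O4 bond (O4 sits on the benzo carbon next to C5–H, not on the one flanked by 8-OMe) is therefore a p-hydroxybenzyl aryl ether. It can be formed from a plain ArCH2 group by way of a p-quinone methide.
- Disconnections: the enal C=C (Wittig, last C–C bond); C3–O4 (dehydrogenative oxa-1,6 closure, trans by relay from C2); C2–H (asymmetric hydrogenation of a Z α-aryloxycinnamic acid); Cα=Cβ (aldol condensation of a ring-A aryl lactone with the pendant aldehyde).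
- Ring order: both benzene rings are bought. A temporary six-membered lactone is built on ring A, joins the two halves with fixed Z geometry, and is then opened. The 1,4-dioxane ring is closed in the key step.
- Stereochemistry: only C2 is set by a catalyst, C3 follows from C2, and the E-enal comes from a stabilised ylide.

Key step: step 12

Assumption: the sense of induction of the spiro Ir catalyst on this doubly ortho-substituted aryloxy substrate is not predicted here. The ligand antipode is chosen after a trial run so that the (S)-acid results.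

**Step 1**
Reactants: 1 methyl 3,4-dihydroxy-5-methoxybenzoate; 2 ethyl bromoacetate
Product: 3 methyl 4-(2-ethoxy-2-oxoethoxy)-3-hydroxy-5-methoxybenzoate
Conditions: KHCO3 (1.05 equiv), 2 (1.0 equiv), DMF, 40 °C
Reagents that add atoms: none
Why: Williamson etherification under acidity control: the 4-OH para to the ester is the most acidic phenol and the only one ionised usefully by one equivalent of bicarbonate, so the CH2CO2Et group should go on the oxygen flanked by OMe (regiochemistry to be confirmed by HMBC/NOE on 3).

**Step 2**
Reactants: 3 methyl 4-(2-ethoxy-2-oxoethoxy)-3-hydroxy-5-methoxybenzoate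
Product: 4 ring-A lactone methyl 8-methoxy-3-oxo-2,3-dihydro-1,4-benzodioxine-6-carboxylate
Conditions: p-TsOH·H2O (cat.), toluene, reflux, EtOH removed (Dean–Stark, 4 Å MS)
Reagents that add atoms: none
Why: Acid-catalysed transesterification (lactonisation) of the neighbouring 3-OH onto the ethyl ester closes an unstrained six-membered aryl lactone and is driven by removal of ethanol, while the methyl benzoate has no partner for ring closure.

**Step 3**
Reactants: 5 5-hydroxyvanillin (3,4-dihydroxy-5-methoxybenzaldehyde)
Product: 6 4-(benzyloxy)-3-hydroxy-5-methoxybenzaldehyde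
Conditions: BnBr (1.0 equiv), NaHCO3 (1.1 equiv), NaI (cat.), DMF, 40 °C
Reagents that add atoms: benzyl bromide, BrCc1ccccc1
Why: Acidity-controlled Williamson etherification: the 4-OH para to the formyl group is ionised selectively by bicarbonate and benzylated, which leaves the 3-OH free.

**Step 4**
Reactants: 6 4-(benzyloxy)-3-hydroxy-5-methoxybenzaldehyde
Product: 7 pendant aldehyde 4-(benzyloxy)-3-methoxy-5-(methoxymethoxy)benzaldehyde
Conditions: MOMCl, i-Pr2NEt, CH2Cl2, 0 °C to rt
Reagents that add atoms: chloromethyl methyl ether, COCCl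
Why: Standard MOM protection of a phenol with a hindered amine base; MOM is chosen because it survives base, hydride, both hydrogenations and Ag2O, and leaves under mild acid at the end.

**Step 5**
Reactants: 4 ring-A lactone; 7 pendant aldehyde
Product: 9 aldol adduct methyl 2-{[4-(benzyloxy)-3-methoxy-5-(methoxymethoxy)phenyl](hydroxy)methyl}-8-methoxy-3-oxo-2,3-dihydro-1,4-benzodioxine-6-carboxylate (diastereomer mixture), via lithium enolate 8 (not isolated)
Conditions: LiHMDS (1.05 equiv), THF, −78 °C; then 7, −78 °C; AcOH quench at −78 °C
Reagents that add atoms: none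
Why: Aldol addition of a lithium glycolate-type lactone enolate to a non-enolisable aldehyde; the low temperature and cold acidic quench keep the aryl-ester enolate from ketene formation and the aldolate from acyl transfer, and the two new centres need no control because both are erased in step 6.

**Step 6**
Reactants: 9 aldol adduct
Product: 11 methyl (2Z)-2-[4-(benzyloxy)-3-methoxy-5-(methoxymethoxy)benzylidene]-8-methoxy-3-oxo-2,3-dihydro-1,4-benzodioxine-6-carboxylate, via benzylic mesylate 10 (not isolated)
Conditions: MsCl, Et3N, CH2Cl2, −10 °C; then DBU, 0 °C to rt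
Reagents that add atoms: methanesulfonyl chloride, CS(=O)(=O)Cl (its atoms stay only in intermediate 10 and leave again on elimination)
Why: Mesylation followed by E1cB elimination across the acidic lactone α-C–H gives the conjugated alkene, and because the ring holds the ether O and C=O in place, the preferred isomer has the aryl group syn to the ring ether oxygen and away from the carbonyl (Z; to be checked by NOE or the vinyl-H/C=O coupling).

**Step 7**
Reactants: 11 (Z)-arylidene lactone
Product: 12 (2Z)-3-[4-(benzyloxy)-3-methoxy-5-(methoxymethoxy)phenyl]-2-[2-hydroxy-6-methoxy-4-(methoxycarbonyl)phenoxy]prop-2-enoic acid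
Conditions: LiOH (2.1 equiv), THF/H2O, 0 °C; then 1 M HCl to pH 3–4 at 0 °C, extracted cold
Reagents that add atoms: lithium hydroxide, [Li+].[OH-] (its oxygen ends up in the CO2H group)
Why: Chemoselective saponification: the aryl lactone with its phenolate leaving group is far more electrophilic than the methyl benzoate, so cold LiOH should open only the ring and unveil the ring-A 3-OH and the directing CO2H with the Z geometry unchanged.

**Step 8**
Reactants: 12 (Z)-α-aryloxycinnamic acid
Product: 13 (2S)-3-[4-(benzyloxy)-3-methoxy-5-(methoxymethoxy)phenyl]-2-[2-hydroxy-6-methoxy-4-(methoxycarbonyl)phenoxy]propanoic acid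
Conditions: [Ir(cod)(spiro phosphine–oxazoline, SIPHOX type)]BArF (1 mol %), H2 (6–10 atm), Et3N (0.5 equiv), MeOH, rt; concentrated below 30 °C and carried on as the open acid/ammonium salt
Reagents that add atoms: none
Why: Carboxy-directed Ir-catalysed asymmetric hydrogenation, a reaction type established for (Z)-α-aryloxy-α,β-unsaturated acids: the carboxylate binds Ir and the chiral spiro pocket selects the alkene face, which sets the (S) centre (later C2), while the homogeneous catalyst leaves benzyl ether, MOM and ester untouched.

**Step 9**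
Reactants: 13 (S)-acid
Product: 14 (2S)-3-[4-(benzyloxy)-3-methoxy-5-(methoxymethoxy)phenyl]-2-[2-hydroxy-4-(hydroxymethyl)-6-methoxyphenoxy]propan-1-ol
Conditions: LiAlH4 (excess), THF, 0 to 40 °C; aq. Rochelle salt work-up at about pH 7
Reagents that add atoms: none
Why: Exhaustive LiAlH4 reduction turns CO2H and CO2Me into CH2OH groups, and the α-centre is safe because the acid is reduced by way of its carboxylate/aluminate, which does not enolise.

**Step 10**
Reactants: 14 phenol diol
Product: 15 4-{[(2S)-1-[4-(benzyloxy)-3-methoxy-5-(methoxymethoxy)phenyl]-3-hydroxypropan-2-yl]oxy}-3-hydroxy-5-methoxybenzaldehyde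
Conditions: activated MnO2 (excess), CH2Cl2, rt
Reagents that add atoms: none
Why: MnO2 oxidises only activated (benzylic) alcohols, so ring-A ArCH2OH becomes ArCHO while the aliphatic CH2OH stays, and the pendant phenol is still benzylated so that no premature quinone methide can form.

**Step 11**
Reactants: 15 O-benzyl aldehyde
Product: 16 3-hydroxy-4-{[(2S)-1-hydroxy-3-[4-hydroxy-3-methoxy-5-(methoxymethoxy)phenyl]propan-2-yl]oxy}-5-methoxybenzaldehyde
Conditions: H2 (1 atm), 10% Pd/C, EtOAc, rt, stopped when 15 is consumed
Reagents that add atoms: none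
Why: Catalytic hydrogenolysis of an aryl benzyl ether is much faster than reduction of an electron-rich trioxygenated benzaldehyde at 1 atm in EtOAc, so the pendant 4-OH should be freed with CHO, MOM and the stereocentre intact.

**Step 12**
Reactants: 16 aldehyde bisphenol
Product: 18 (2R,3R)-3-[4-hydroxy-3-methoxy-5-(methoxymethoxy)phenyl]-2-(hydroxymethyl)-8-methoxy-2,3-dihydro-1,4-benzodioxine-6-carbaldehyde, via p-quinone methide 17 (not isolated)
Conditions: Ag2O (2.5 equiv), 4 Å MS, CH2Cl2 (ca. 5 mM), Ar, dark, rt; filtration through Celite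
Reagents that add atoms: none
Why: Proposed new method: Ag2O removes two electrons and two protons (the phenolic O–H, then the benzylic C–H, by way of a phenoxyl radical whose ortho positions are blocked by OMe and OMOM) from the 4-hydroxy-3-methoxy-5-(methoxymethoxy)benzyl unit of 16 to give p-quinone methide 17, and the ring-A 3-OH then adds to the exocyclic methide carbon (oxa-1,6-addition), which rearomatises the pendant ring and forms the C3–O4 bond. The closest known reaction types are the Ag2O dehydrogenation of 4-alkyl-2,6-dialkoxyphenols to p-quinone methides that take up O-nucleophiles in the 1,6 sense, and the phenol-onto-quinone-methide closure that ends biomimetic oxidative couplings to trans-1,4-benzodioxane neolignans; what is untested is entry into such a β-aryloxy quinone methide by C–H oxidation next to an existing stereocentre. The 1,4-dioxane ring closes in a 6-exo-trig mode. The new C3 centre is controlled by the hydrogenation-derived C2 centre through a half-chair transition state with aryl and CH2OH both pseudo-equatorial (trans, 2R,3R), and since the p-hydroxybenzyl aryl ether can reopen to 17, any cis isomer should drain to the more stable trans isomer (a trace of PPTS can speed this). Chemoselectivity for the pendant phenol rests on its electron-rich syringol-type pattern with a para CH2, whereas the ring-A phenol sits on a formyl-bearing ring with no para alkyl group, and the free CH2OH could only close an oxetane. Neutral, dry and dilute conditions are chosen to hold back tautomerisation of 17 to a styryl enol ether or loss of formaldehyde, either of which would erase C2.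

**Step 13**
Reactants: 18 benzodioxane aldehyde; 19 (triphenylphosphoranylidene)acetaldehyde
Product: 20 (2E)-3-{(2R,3R)-3-[4-hydroxy-3-methoxy-5-(methoxymethoxy)phenyl]-2-(hydroxymethyl)-8-methoxy-2,3-dihydro-1,4-benzodioxin-6-yl}prop-2-enal
Conditions: 19 (1.2 equiv), toluene, 75 °C, stopped at mono-homologation
Reagents that add atoms: none
Why: Wittig olefination with a stabilised formyl ylide gives the E-enal; the ylide is too weakly basic to deprotonate the phenol or CH2OH, and a small excess at moderate temperature limits a second homologation.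

**Step 14**
Reactants: 20 MOM-protected enal
Product: 21 target (2E)-3-[(2R,3R)-3-(3,4-dihydroxy-5-methoxyphenyl)-2-(hydroxymethyl)-8-methoxy-2,3-dihydro-1,4-benzodioxin-6-yl]prop-2-enal
Conditions: 2 M aq. HCl, THF/i-PrOH, 40 °C, Ar
Reagents that add atoms: none
Why: Acid-catalysed acetal hydrolysis removes the aryl MOM ether; the enal, the aryl methyl ethers and C2 are inert to dilute acid, and any reversible opening at the p-hydroxybenzylic C3 can only return the more stable trans isomer.

**Compound list**
1 | methyl 3,4-dihydroxy-5-methoxybenzoate | COC(=O)c1cc(O)c(O)c(OC)c1 | starting material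
2 | ethyl bromoacetate | CCOC(=O)CBr | starting material
3 | methyl 4-(2-ethoxy-2-oxoethoxy)-3-hydroxy-5-methoxybenzoate | COC(=O)c1cc(O)c(OCC(=O)OCC)c(OC)c1 | intermediate
4 | methyl 8-methoxy-3-oxo-2,3-dihydro-1,4-benzodioxine-6-carboxylate | COC(=O)c1cc(OC)c2OCC(=O)Oc2c1 | intermediate
5 | 5-hydroxyvanillin | O=Cc1cc(O)c(O)c(OC)c1 | starting material
6 | 4-(benzyloxy)-3-hydroxy-5-methoxybenzaldehyde | O=Cc1cc(O)c(OCc2ccccc2)c(OC)c1 | intermediate
7 | 4-(benzyloxy)-3-methoxy-5-(methoxymethoxy)benzaldehyde | O=Cc1cc(OC)c(OCc2ccccc2)c(OCOC)c1 | intermediate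
8 | lithium enolate of lactone 4 (formed in the flask) | COC(=O)c1cc(OC)c2OC=C([O-])Oc2c1.[Li+] | intermediate
9 | aldol adduct (racemic diastereomer mixture, both centres erased in step 6) | COC(=O)c1cc(OC)c2OC(C(O)c3cc(OC)c(OCc4ccccc4)c(OCOC)c3)C(=O)Oc2c1 | intermediate
10 | benzylic mesylate of 9 (formed in the flask) | COC(=O)c1cc(OC)c2OC(C(OS(C)(=O)=O)c3cc(OC)c(OCc4ccccc4)c(OCOC)c3)C(=O)Oc2c1 | intermediate
11 | (Z)-arylidene lactone | COC(=O)c1cc(OC)c2O/C(=C\c3cc(OC)c(OCc4ccccc4)c(OCOC)c3)C(=O)Oc2c1 | intermediate
12 | (Z)-α-aryloxycinnamic acid with free ring-A 3-OH | COC(=O)c1cc(OC)c(O/C(=C\c2cc(OC)c(OCc3ccccc3)c(OCOC)c2)C(=O)O)c(O)c1 | intermediate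
13 | (S)-2-aryloxy-3-arylpropanoic acid | COC(=O)c1cc(OC)c(O[C@@H](Cc2cc(OC)c(OCc3ccccc3)c(OCOC)c2)C(=O)O)c(O)c1 | intermediate
14 | (S)-phenol diol | OCc1cc(OC)c(O[C@@H](Cc2cc(OC)c(OCc3ccccc3)c(OCOC)c2)CO)c(O)c1 | intermediate
15 | (S)-O-benzyl aldehyde | O=Cc1cc(OC)c(O[C@@H](Cc2cc(OC)c(OCc3ccccc3)c(OCOC)c2)CO)c(O)c1 | intermediate
16 | (S)-aldehyde bisphenol, key-step precursor | O=Cc1cc(OC)c(O[C@@H](Cc2cc(OC)c(O)c(OCOC)c2)CO)c(O)c1 | intermediate
17 | p-quinone methide (formed in the flask; geometry of the exocyclic C=C immaterial) | O=Cc1cc(OC)c(O[C@@H](C=C2C=C(OC)C(=O)C(OCOC)=C2)CO)c(O)c1 | intermediate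
18 | (2R,3R)-trans-benzodioxane aldehyde | COc1cc([C@H]2Oc3cc(C=O)cc(OC)c3O[C@@H]2CO)cc(OCOC)c1O | intermediate
19 | (triphenylphosphoranylidene)acetaldehyde | O=CC=P(c1ccccc1)(c1ccccc1)c1ccccc1 | starting material
20 | MOM-protected (E)-enal | COc1cc([C@H]2Oc3cc(/C=C/C=O)cc(OC)c3O[C@@H]2CO)cc(OCOC)c1O | intermediate
21 | CNP0103768.1 | COc1cc([C@H]2Oc3cc(/C=C/C=O)cc(OC)c3O[C@@H]2CO)cc(O)c1O | target

**Total step count:** 14. **Longest linear sequence:** 12 (steps 1–2 or 3–4, then 5–14).

**Steps most likely to fail**

**1. Step 12 (proposed new method).**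
- What may go wrong: tautomerisation of the quinone methide or loss of formaldehyde, either with loss of the C2 information. Competing one-electron oxidation and coupling at the ring-A phenol, or capture of the methide by adventitious water, are also possible.
- Fallback (known chemistry, biomimetic oxidative cross-coupling) sets out from 7 and 5 and returns at 18. Aldehyde 7 is debenzylated (H2, Pd/C, EtOAc) to 4-hydroxy-3-methoxy-5-(methoxymethoxy)benzaldehyde F1. Ethyl (triphenylphosphoranylidene)acetate in warm toluene then gives the ethyl (E)-cinnamate F2, and DIBAL-H reduces it to the sinapyl-type (E)-cinnamyl alcohol F3.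
- Ag2CO3 (or Ag2O) in benzene/acetone couples F3 with catechol 5: the β-carbon of the cinnamyl radical bonds to the 4-O of 5, and the 3-OH then closes on the resulting quinone methide. This gives the racemic trans-benzodioxane aldehyde F4. Any regioisomer is removed by chromatography, and preparative HPLC on a chiral phase gives 18.

**2. Step 8.**
- What may go wrong: slow turnover or eroded facial selectivity, because the free ortho-phenol and the doubly ortho-substituted aryloxy group compete with the carboxylate for iridium. Relactonisation followed by epimerisation on handling is a further risk.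
- Fallback (resolution in place of asymmetric catalysis) sets out from 12 and returns at 13. The alkene is saturated without stereocontrol (H2, Pd/C poisoned with 2,2'-bipyridyl so that the aryl benzyl ether is spared, MeOH) to the racemic acid F5.
- F5 is resolved by crystallisation of its diastereomeric salt with 1-phenylethylamine F6, the amine enantiomer that crystallises with the (S)-acid being chosen by screening. Cold dilute acid then releases 13.

**3. Step 13.**
- What may go wrong: a second olefination of the more electrophilic enal product, sluggish reaction of the electron-rich aryl aldehyde, or thermal reopening at C3 on long heating.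
- Fallback (ester homologation with redox adjustment) sets out from 18 and returns at 20. Ethyl (triphenylphosphoranylidene)acetate gives the ethyl (E)-acrylate F7, which cannot homologate further. DIBAL-H at −78 °C gives the (E)-allylic alcohol F8, and MnO2 oxidises only the allylic alcohol to 20.

**Further compounds**
F1 | step 12 | 4-hydroxy-3-methoxy-5-(methoxymethoxy)benzaldehyde | O=Cc1cc(OC)c(O)c(OCOC)c1
F2 | step 12 | ethyl (E)-3-[4-hydroxy-3-methoxy-5-(methoxymethoxy)phenyl]prop-2-enoate | CCOC(=O)/C=C/c1cc(OC)c(O)c(OCOC)c1
F3 | step 12 | (E)-4-(3-hydroxyprop-1-enyl)-2-methoxy-6-(methoxymethoxy)phenol | OC/C=C/c1cc(OC)c(O)c(OCOC)c1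
F4 | step 12 | racemic trans-benzodioxane aldehyde (18 plus its enantiomer) | COc1cc([C@H]2Oc3cc(C=O)cc(OC)c3O[C@@H]2CO)cc(OCOC)c1O.COc1cc([C@@H]2Oc3cc(C=O)cc(OC)c3O[C@H]2CO)cc(OCOC)c1O
F5 | step 8 | racemic 2-aryloxy-3-arylpropanoic acid (13 plus its enantiomer) | COC(=O)c1cc(OC)c(O[C@@H](Cc2cc(OC)c(OCc3ccccc3)c(OCOC)c2)C(=O)O)c(O)c1.COC(=O)c1cc(OC)c(O[C@H](Cc2cc(OC)c(OCc3ccccc3)c(OCOC)c2)C(=O)O)c(O)c1
F6 | step 8 | 1-phenylethylammonium salt of 13 (one amine enantiomer, whose configuration the SMILES omits) | COC(=O)c1cc(OC)c(O[C@@H](Cc2cc(OC)c(OCc3ccccc3)c(OCOC)c2)C(=O)[O-])c(O)c1.CC([NH3+])c1ccccc1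
F7 | step 13 | ethyl (E)-3-{(2R,3R)-3-[4-hydroxy-3-methoxy-5-(methoxymethoxy)phenyl]-2-(hydroxymethyl)-8-methoxy-2,3-dihydro-1,4-benzodioxin-6-yl}prop-2-enoate | COc1cc([C@H]2Oc3cc(/C=C/C(=O)OCC)cc(OC)c3O[C@@H]2CO)cc(OCOC)c1O
F8 | step 13 | (E)-allylic alcohol of the benzodioxane | COc1cc([C@H]2Oc3cc(/C=C/CO)cc(OC)c3O[C@@H]2CO)cc(OCOC)c1O
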